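## Structural features

The target is a (3S)-isoflavanone: a chroman-4-one in which benzo ring A is fused to the dihydropyranone ring C, with aryl ring B attached at C3. Ring A carries phenols at C5 (hydrogen-bonded to the C4 carbonyl) and C7. Ring B is 1',2',3',4'-tetrasubstituted: a 2'-phenol, a 3'-geranyl chain with two trisubstituted alkenes, and a 4'-methyl ether, so the phenol is flanked by the link to C3 and by the side chain. C3 is the only stereocentre, with no neighbour to relay from; it is tertiary, benzylic and alpha to the ketone, hence acidic and easily racemised through the enol. The CIP order at C3 is C4 > C2 > C1' > H, which makes the drawn configuration S. The fragile elements are this centre, the three electron-rich phenols, and the geranyl alkenes, which cyclise onto O2' under acid (chroman formation), add electrophilic halogen and rule out hydrogenation. The real difficulty is not the skeleton (a deoxybenzoin plus one carbon) but creating C3 enantioselectively late and never exposing it afterwards to base or strong acid, together with the regiocontrolled assembly of ring B. The key step exploits the fact that C2 is an isolated methylene bonded only to O1 and C3: it can travel as the methyl group of a ring A methyl ether ortho to the C4 acyl group and be joined to C3 by insertion of a C3 carbenoid into one of its C–H bonds.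

## Logic of the disconnections

**15 back to 14.** The O–H bonds at O5, O7 and O2' become O–Si bonds. Free phenols would capture a carbenoid by O–H insertion and consume base in the enolate steps, and a free 2'-phenol next to the geranyl chain invites chroman formation. Silyl ethers offer a carbenoid no oxygen-activated C–H bond and leave under fluoride without acid or base strong enough to enolise C3. Nothing is gained in skeleton; the gain is an end game of one operation. The forward step needs a buffered fluoride source and a neutral work-up.

**14 back to 13.** The C2–C3 bond is cut: C2 returns to the methyl group of the ring A methyl ether, C3 to a diazo-bearing carbon between the C4 carbonyl and ring B. This is the one cut that removes ring C and the only stereocentre together and leaves an achiral deoxybenzoin skeleton with C2 already at the right oxidation level. The forward step must choose the methoxy C–H over every other C–H, choose insertion over attack on oxygen lone pairs, and choose one carbenoid face. For that reason all three phenols in 13 carry tert-butyldimethylsilyl groups. A tert-butyldiphenylsilyl group on O2' is avoided: its phenyl rings are targets for an electrophilic carbenoid (Buchner-type addition), it is hard to place on a phenol with two ortho substituents, and it crowds both the aryl bromide and the carbenoid carbon. A single kind of silyl group also allows one uniform deprotection.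

**13 back to 12.** The C=N2 unit is removed, leaving the doubly activated methylene (benzylic and alpha to the ketone). The diazo group is the most sensitive function of the route, so it is introduced last before use. The forward diazo transfer needs a base mild enough for three aryl silyl ethers.

**12 back to 9 and 11.** The bond between the alpha-carbon (future C3) and C1' is cut. This divides the molecule into halves of similar size, each carrying its own substituent pattern, and makes the route convergent. The forward arylation must tolerate an ortho-silyloxy aryl bromide and a methyl ketone whose enolate sits next to a silyl ether, hence a weak, insoluble base.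

**11 back to 10.** Two O–Si bonds are cut. In 10 the methyl ether already sits on the oxygen that becomes O1, so no selective methylation is needed. The forward silylation must also reach the hydrogen-bonded phenol.

**9 back to 8 and 7.** The O–Si bond is cut and the phenol is traced to its methoxymethyl ether. The methoxymethyl group is needed as the directing group for ring metalation but cannot be carried on: its OCH2O hydrogens would lie in a 1,5 relationship to the carbenoid carbon. The exchange costs two steps. The forward acetal cleavage must not let the liberated phenol add to the neighbouring alkene.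

**7 back to 5 (through 6).** The C–Br bond is cut. The bromine must sit ortho to the protected phenol and para to the methyl ether; electrophilic bromination would be regiochemically ambiguous and would attack the alkenes. Directed metalation followed by a bromine-transfer reagent answers both points. The forward step requires ring lithiation next to the methoxymethoxy group, not next to the methoxy group or at the benzylic–allylic CH2.

**5 back to 2 and 3 (through 4), and 2 back to 1.** The aryl–CH2 bond of the side chain is cut at the carbon between the two oxygens, the most acidic ring position, so the first lithiation is unambiguous. 3 brings the complete E-configured chain. The forward allylation must go at the primary carbon of 3 without allylic transposition. 2 arises from 1 by protection.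

## Other disconnections considered

**Alternative 1:** Ring B is dismantled across C1'–C2', C2'–C3' and C4'–C5'. This leaves a chromone carrying a four-carbon diazo enone at C3, (E)-1-diazo-4-[5,7-bis(methoxymethoxy)-4-oxo-4H-chromen-3-yl]but-3-en-2-one A1, and a geranyl-derived ynol ether, (E)-1-methoxy-5,9-dimethyldeca-4,8-dien-1-yne A3.

- Forward key step: irradiation of A1 would cause Wolff rearrangement to the vinylketene A2. A2 would add to A3 by [2+2] cycloaddition; four-electron ring opening, six-electron ring closure and tautomerisation (a Danheiser-type benzannulation) would give the isoflavone A4 with the 2'-phenol free.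
- In its favour: the whole 2'-hydroxy-3'-geranyl-4'-methoxy pattern is written in one regiodefined operation, fixed by the polarity of A3, and O2' needs no protecting group. On ring B regiochemistry this plan is the better one; the chosen plan needs two directed lithiations and a protecting-group exchange.
- Against it: A4 is planar at C3, so the only stereocentre is still to come. Conjugate reduction of C2=C3 delivers hydride to C2 and leaves C3 to enolate protonation, for which dependable enantiocontrol is lacking; hydrogenation is barred by the geranyl alkenes. A3 is a skipped enyne and an ynol ether, prone to isomerise, and must be made for the purpose. The chromone chromophore of A1 competes for light. The methoxymethyl ethers must finally leave under acid with C3 and the geranyl chain exposed.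
- Comparison: a pericyclic cascade under neutral conditions is the more predictable in chemoselectivity than a carbenoid insertion; on that point the alternative is the better. Only the chosen plan creates C3 in the step that closes the ring. Step counts to the key step should be similar, but the alternative then needs a reduction, a separate stereochemical solution and an acidic deprotection, against one fluoride step.

**Alternative 2:** The cuts are C3–C4 and O1–C2, dividing the molecule into a ring A benzodioxinone, 5,7-bis(tert-butyldimethylsilyloxy)-2,2-dimethyl-4H-1,3-benzodioxin-4-one A5, and a ring B enol ether, tert-butyl{2-geranyl-3-methoxy-6-[(E)-2-methoxyethenyl]phenoxy}dimethylsilane A7.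

- Forward key step: photochemical cycloreversion of A5 would unmask the quinoketene A6, an electron-poor heterodiene. The aryl-bearing, nucleophilic carbon of A7 would attack its ketene carbon (C3–C4) and the ring oxygen would close on the alkoxy-bearing carbon (O1–C2), giving the 2-methoxyisoflavanone A8.
- In its favour: it is the most convergent of the four plans. Ring C would form from two halves of equal size without metal, base or diazo compound, and the same silyl protection can be used. On convergence, mildness and hazard of the ring-forming step it is the better plan; on protecting-group scheme it is the equal.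
- Against it: C2 arrives at the acetal oxidation level and must be reduced to a methylene with a silane and a Lewis acid in the presence of silyl ethers and geranyl alkenes; otherwise A8 loses its 2-methoxy group by elimination and C3 is flattened. Neither stereocentre of A8 is controlled, so C3 would emerge racemic and a resolution or deracemising sequence would be added. A7 is hindered by its ortho silyloxy group, and a slow cycloaddition gives A6 time to dimerise.
- Comparison: the chosen plan has C2 at the correct oxidation level from the start and lets the catalyst set C3. The alternative is likely equal in steps up to A8 and two to four steps longer after it.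

**Alternative 3:** The cut is the aryl ether bond O1–C8a, after C4 has been taken back to a protected carbinol. The precursor is the bromo alcohol (2S,3R)-3-[2-bromo-4,6-bis(methoxymethoxy)phenyl]-3-(tert-butyldimethylsilyloxy)-2-[3-geranyl-4-methoxy-2-(methoxymethoxy)phenyl]propan-1-ol A9. It would be assembled by an auxiliary-controlled aldol union of the two ring halves, silylation of the new carbinol and reductive release of the auxiliary.

- Forward key step: Pd(OAc)2 with a bulky biarylphosphine and Cs2CO3 would effect oxidative addition into the aryl bromide, alkoxide binding and C–O reductive elimination, giving the trans-(3S)-isoflavan-4-ol silyl ether A10.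
- In its favour: C3 would be set by a very dependable asymmetric reaction and would stay non-acidic, flanked by a carbinol, until the late oxidation. On security of configuration during the synthesis this plan is the better one. The palladium etherification is as mature as the palladium arylation of the chosen plan.
- Against it: C4 is built at the wrong oxidation level, so desilylation and oxidation must follow. Three methoxymethyl ethers then have to leave under acid at the very stage where C3 has become epimerisable and the geranyl chain can cyclise. The auxiliary is stoichiometric, both halves need longer preparation, and beta-hydride elimination of the palladium alkoxide and hindrance at the doubly ortho-substituted bromide threaten the closure.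
- Comparison: more reliable stereochemistry, at the price of redox detours and an estimated fifteen steps against ten.

Key step: step 9

Remarks on the chemistry:
- Geranyl means (2E)-3,7-dimethylocta-2,6-dien-1-yl. TBS is tert-butyldimethylsilyl, MOM is methoxymethyl, p-ABSA is 4-acetamidobenzenesulfonyl azide, XPhos is 2-dicyclohexylphosphino-2',4',6'-triisopropylbiphenyl, and Rh2(PTTL)4 is dirhodium tetrakis(N-phthaloyl-tert-leucinate).
- The enantiomer of the ligand set in step 9 is chosen to deliver the 3S product; nothing else changes with that choice.
- Hazards: MOMCl is a carcinogen and is handled as a solution in a closed system. p-ABSA is chosen as a sulfonyl azide of low shock sensitivity. 13 is kept in solution, cold and away from light.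

## Route

Step 1
Reactants: 1 3-methoxyphenol
Product: 2 1-methoxy-3-(methoxymethoxy)benzene
Conditions: MOMCl, i-Pr2NEt, CH2Cl2, 0 °C → rt
Reagents that add atoms: chloromethyl methyl ether, COCCl
Why: O-Alkylation of the phenol (Williamson-type acetal formation). The MOM ether resists organolithiums and is the strongest alkoxy-type directing group for the two ring metalations that follow.

Step 2
Reactants: 2 1-methoxy-3-(methoxymethoxy)benzene; 3 geranyl bromide
Product: 5 2-geranyl-1-methoxy-3-(methoxymethoxy)benzene, via [2-methoxy-6-(methoxymethoxy)phenyl]lithium 4 (not isolated)
Conditions: n-BuLi, THF, 0 °C; then CuI (10 mol%), 3, −78 °C → rt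
Reagents that add atoms: none
Why: Directed ortho-metalation; both oxygens direct n-BuLi to the carbon between them. Copper-catalysed allylic substitution of the aryl anion on the primary allylic bromide should proceed at the primary carbon and keep the E alkene.

Step 3
Reactants: 5 2-geranyl-1-methoxy-3-(methoxymethoxy)benzene
Product: 7 1-bromo-3-geranyl-4-methoxy-2-(methoxymethoxy)benzene, via [3-geranyl-4-methoxy-2-(methoxymethoxy)phenyl]lithium 6 (not isolated)
Conditions: n-BuLi, TMEDA, Et2O, 0 °C → rt; then BrCl2C–CCl2Br, −78 °C → rt
Reagents that add atoms: 1,2-dibromotetrachloroethane, BrC(Cl)(Cl)C(Cl)(Cl)Br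
Why: Second directed ortho-metalation; the chelating MOM ether outranks the methyl ether as director, so lithiation is expected ortho to OMOM and para to OMe. Bromine transfer from the polyhaloethane to the aryllithium avoids any electrophilic bromine that would add to the geranyl alkenes.

Step 4
Reactants: 7 1-bromo-3-geranyl-4-methoxy-2-(methoxymethoxy)benzene
Product: 8 6-bromo-2-geranyl-3-methoxyphenol
Conditions: aq. HCl (3 M), MeOH, rt → 40 °C, stopped at full conversion
Reagents that add atoms: none
Why: Acid-catalysed transacetalisation of the MOM ether to methanol. Dilute acid at low temperature is the usual way to free phenols beside prenyl-type chains without chroman formation, and the ortho bromine lowers the nucleophilicity of the phenol further.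

Step 5
Reactants: 8 6-bromo-2-geranyl-3-methoxyphenol
Product: 9 (6-bromo-2-geranyl-3-methoxyphenoxy)(tert-butyl)dimethylsilane
Conditions: TBSCl, imidazole, DMAP (cat.), DMF, rt → 40 °C
Reagents that add atoms: tert-butyldimethylsilyl chloride, CC(C)(C)[Si](C)(C)Cl
Why: Imidazole-promoted O-silylation. TBS is small enough for a phenol with two ortho substituents and carries neither oxygen-activated C–H bonds nor aryl rings that a carbenoid could attack.

Step 6
Reactants: 10 2',4'-dihydroxy-6'-methoxyacetophenone
Product: 11 2',4'-bis(tert-butyldimethylsilyloxy)-6'-methoxyacetophenone
Conditions: TBSCl, imidazole, DMF, rt → 50 °C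
Reagents that add atoms: tert-butyldimethylsilyl chloride, CC(C)(C)[Si](C)(C)Cl
Why: O-Silylation of both phenols; the hydrogen-bonded 2'-phenol reacts more slowly and needs excess reagent and warming. The chloride with imidazole does not enolise the methyl ketone.

Step 7
Reactants: 9 (6-bromo-2-geranyl-3-methoxyphenoxy)(tert-butyl)dimethylsilane; 11 2',4'-bis(tert-butyldimethylsilyloxy)-6'-methoxyacetophenone
Product: 12 1-[2-methoxy-4,6-bis(tert-butyldimethylsilyloxy)phenyl]-2-[2-(tert-butyldimethylsilyloxy)-3-geranyl-4-methoxyphenyl]ethanone
Conditions: Pd(OAc)2 (5 mol%), XPhos (10 mol%), K3PO4, toluene, 80 °C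
Reagents that add atoms: none
Why: Palladium-catalysed alpha-arylation of a ketone (Buchwald–Hartwig type): oxidative addition of 9 to zerovalent palladium formed in situ, enolate binding, and C–C reductive elimination driven by the bulky biarylphosphine. The weak, insoluble base K3PO4 is chosen to spare the aryl silyl ethers, and the hindered product enolate should not arylate a second time.

Step 8
Reactants: 12 1-[2-methoxy-4,6-bis(tert-butyldimethylsilyloxy)phenyl]-2-[2-(tert-butyldimethylsilyloxy)-3-geranyl-4-methoxyphenyl]ethanone
Product: 13 2-diazo-1-[2-methoxy-4,6-bis(tert-butyldimethylsilyloxy)phenyl]-2-[2-(tert-butyldimethylsilyloxy)-3-geranyl-4-methoxyphenyl]ethanone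
Conditions: p-ABSA, DBU, MeCN, 0 °C → rt, dark
Reagents that add atoms: 4-acetamidobenzenesulfonyl azide, CC(=O)Nc1ccc(cc1)S(=O)(=O)N=[N+]=[N-]
Why: Regitz diazo transfer; the methylene is benzylic and alpha to the ketone, so DBU gives enough enolate to attack the terminal nitrogen of the sulfonyl azide, and the adduct collapses to the diazo ketone and the sulfonamide. The conditions are anhydrous and non-nucleophilic, so the silyl ethers should persist.

Step 9
Reactants: 13 2-diazo-1-[2-methoxy-4,6-bis(tert-butyldimethylsilyloxy)phenyl]-2-[2-(tert-butyldimethylsilyloxy)-3-geranyl-4-methoxyphenyl]ethanone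
Product: 14 (3S)-5,7-bis(tert-butyldimethylsilyloxy)-3-[2-(tert-butyldimethylsilyloxy)-3-geranyl-4-methoxyphenyl]chroman-4-one
Conditions: Rh2(PTTL)4 (2 mol%, whichever enantiomer gives 3S), 4 Å MS, CH2Cl2, 13 added over 2 h, 0 °C → rt
Reagents that add atoms: none
Why: Rh2(PTTL)4, a dimer of divalent rhodium, is attacked by the diazo carbon of 13, nitrogen is lost, and an electrophilic carbenoid flanked by the aroyl acceptor and the ring B donor results at the future C3. This carbenoid takes up a C–H bond of the ortho methoxy group of ring A in a concerted but asynchronous three-centre transition state, with hydride-like transfer to carbon and positive charge at the methyl carbon stabilised by the ether oxygen, so that C2–C3 forms and the catalyst is released. The closest known reaction type is the dirhodium-catalysed intramolecular C–H insertion next to the ether oxygen of ortho-alkoxyaryl diazo ketones, which gives chroman-4-ones, together with insertion of aryl-substituted carbenoids into methyl ether C–H bonds; the present case combines the two on a primary C–H. Ring C closes as a six-membered ring (C3, C4, C4a, C8a, O1, C2) by 1,6-insertion. C3 is the only new stereocentre and is fixed in the insertion event, when the C–H bond adds to one face of the rhodium–carbon bond; the face is chosen by the chiral pocket of the four phthalimido tert-leucinate ligands, since the substrate is achiral. Site selectivity is needed against the silyl methyl groups and the geranyl chain: only the methoxy C–H bonds are oxygen-activated, the silyl groups offer unactivated primary C–H bonds and no aryl rings, and the geranyl chain sits meta to C1', where neither its alkenes nor its allylic hydrogens can reach the carbenoid within the molecule. Chemoselectivity is needed against attack on oxygen lone pairs (oxonium ylide, then methyl or silyl shift), Wolff rearrangement and bimolecular carbenoid reactions: the donor aryl group tempers the carbenoid, the tert-butyl groups screen the silyl ether oxygens, and slow addition at high dilution keeps the diazo concentration low. The medium is neutral and aprotic, so the new C3–H should not be enolised.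

Step 10
Reactants: 14 (3S)-5,7-bis(tert-butyldimethylsilyloxy)-3-[2-(tert-butyldimethylsilyloxy)-3-geranyl-4-methoxyphenyl]chroman-4-one
Product: 15 (3S)-5,7-dihydroxy-3-(3-geranyl-2-hydroxy-4-methoxyphenyl)chroman-4-one
Conditions: HF·pyridine, pyridine, THF, 0 °C → rt; pH 7 phosphate buffer work-up
Reagents that add atoms: none
Why: Fluoride-driven cleavage of the three aryl Si–O bonds, pulled by the strength of the Si–F bond. The pyridine-buffered medium is too weakly basic to enolise C3 and too weakly acidic to cyclise the 2'-phenol onto the geranyl chain, so the configuration set in step 9 should be kept.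

## Compound list

1 | 3-methoxyphenol | COc1cccc(O)c1 | starting material
2 | 1-methoxy-3-(methoxymethoxy)benzene | COCOc1cccc(OC)c1 | intermediate
3 | geranyl bromide, (2E)-1-bromo-3,7-dimethylocta-2,6-diene | CC(C)=CCC/C(C)=C/CBr | starting material
4 | [2-methoxy-6-(methoxymethoxy)phenyl]lithium | COCOc1cccc(OC)c1[Li] | intermediate (not isolated)
5 | 2-geranyl-1-methoxy-3-(methoxymethoxy)benzene | COCOc1cccc(OC)c1C/C=C(\C)CCC=C(C)C | intermediate
6 | [3-geranyl-4-methoxy-2-(methoxymethoxy)phenyl]lithium | COCOc1c([Li])ccc(OC)c1C/C=C(\C)CCC=C(C)C | intermediate (not isolated)
7 | 1-bromo-3-geranyl-4-methoxy-2-(methoxymethoxy)benzene | COCOc1c(Br)ccc(OC)c1C/C=C(\C)CCC=C(C)C | intermediate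
8 | 6-bromo-2-geranyl-3-methoxyphenol | COc1ccc(Br)c(O)c1C/C=C(\C)CCC=C(C)C | intermediate
9 | (6-bromo-2-geranyl-3-methoxyphenoxy)(tert-butyl)dimethylsilane | COc1ccc(Br)c(O[Si](C)(C)C(C)(C)C)c1C/C=C(\C)CCC=C(C)C | intermediate
10 | 2',4'-dihydroxy-6'-methoxyacetophenone | COc1cc(O)cc(O)c1C(C)=O | starting material
11 | 2',4'-bis(tert-butyldimethylsilyloxy)-6'-methoxyacetophenone | COc1cc(O[Si](C)(C)C(C)(C)C)cc(O[Si](C)(C)C(C)(C)C)c1C(C)=O | intermediate
12 | 1-[2-methoxy-4,6-bis(tert-butyldimethylsilyloxy)phenyl]-2-[2-(tert-butyldimethylsilyloxy)-3-geranyl-4-methoxyphenyl]ethanone | COc1cc(O[Si](C)(C)C(C)(C)C)cc(O[Si](C)(C)C(C)(C)C)c1C(=O)Cc1ccc(OC)c(C/C=C(\C)CCC=C(C)C)c1O[Si](C)(C)C(C)(C)C | intermediate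
13 | 2-diazo-1-[2-methoxy-4,6-bis(tert-butyldimethylsilyloxy)phenyl]-2-[2-(tert-butyldimethylsilyloxy)-3-geranyl-4-methoxyphenyl]ethanone | COc1cc(O[Si](C)(C)C(C)(C)C)cc(O[Si](C)(C)C(C)(C)C)c1C(=O)C(=[N+]=[N-])c1ccc(OC)c(C/C=C(\C)CCC=C(C)C)c1O[Si](C)(C)C(C)(C)C | intermediate
14 | (3S)-5,7-bis(tert-butyldimethylsilyloxy)-3-[2-(tert-butyldimethylsilyloxy)-3-geranyl-4-methoxyphenyl]chroman-4-one | COc1ccc([C@H]2COc3cc(O[Si](C)(C)C(C)(C)C)cc(O[Si](C)(C)C(C)(C)C)c3C2=O)c(O[Si](C)(C)C(C)(C)C)c1C/C=C(\C)CCC=C(C)C | intermediate
15 | (3S)-5,7-dihydroxy-3-(3-geranyl-2-hydroxy-4-methoxyphenyl)chroman-4-one | COc1ccc([C@H]2COc3cc(O)cc(O)c3C2=O)c(O)c1C/C=C(\C)CCC=C(C)C | target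

## Step count and least certain steps

Total: 10 steps. Longest linear sequence: 9 steps (steps 1–5 and 7–10, from 1); the ring A branch is one step (step 6).

**Step 9 (key step).** The carbenoid may be diverted before it reaches the methyl C–H bond. The target C–H is primary, the least reactive class, while the lone pairs of the ortho methoxy and silyloxy oxygens lie equally close, so ylide formation followed by methyl or silyl migration can compete. In addition, face selection rests on the catalyst alone and the acyl tether can fold toward either face, so enantioselectivity may be incomplete. The fallback takes stereocontrol away from the insertion, so that the ring-closing catalyst can be chosen for chemoselectivity only. Setting out from 13, an achiral catalyst of divalent rhodium, Rh2(esp)2 (dirhodium bis(α,α,α',α'-tetramethyl-1,3-benzenedipropanoate)), in CH2Cl2 should give the racemic isoflavanone tris(silyl ether) F1. F1 would then undergo asymmetric transfer hydrogenation under dynamic kinetic resolution with RuCl[(S,S)-TsDPEN](p-cymene) and HCO2H/Et3N. C3 equilibrates through the enol under the amine while one enantiomer is reduced faster, which should give the cis-(3S,4S)-isoflavan-4-ol tris(silyl ether) F2; the mirror-image ligand would be used if the sense proves opposite. Oxidation of F2 with Dess–Martin periodinane and NaHCO3 in CH2Cl2 at 0 °C re-forms the ketone without base and comes back to the route at 14.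

**Step 7.** Silyl loss or oxygen-to-oxygen silyl migration may occur, from the phenol oxygen ortho to the acetyl group onto the enolate oxygen under hot basic conditions. Reductive elimination at the ortho-silyloxy aryl palladium centre may also be slow, which favours hydrodebromination. The fallback forms the aryl–carbon bond on a diazo compound at room temperature, without a hot enolate, and bypasses 12 and step 8:
- From 11, LiN(SiMe3)2 in THF at −78 °C gives the lithium enolate F3, which is acylated in the same flask with 2,2,2-trifluoroethyl trifluoroacetate to the trifluoroacetyl ketone F4.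
- Mesyl azide and Et3N in MeCN convert F4 by detrifluoroacetylative diazo transfer into the diazomethyl ketone F5.
- Separately, 9 is converted by aromatic Finkelstein exchange (CuI, NaI, trans-N,N'-dimethylcyclohexane-1,2-diamine, dioxane, 110 °C) into the aryl iodide F6.
- Coupling of F5 with F6 under Pd(PPh3)4, Ag2CO3 and Et3N in toluene at room temperature arylates the diazo carbon with the diazo group retained and comes back to the route at 13.

**Step 8.** Diazo transfer may stall: the methylene lies between an aroyl group with two ortho substituents and an ortho-silyloxy aryl ring, so attack of the enolate on the sulfonyl azide is slow, and long exposure to DBU risks silyl cleavage. The fallback installs the diazo group through a hydrazone. Setting out from 12, aerobic oxidation (O2, DABCO cat., DMF, 80 °C) gives the 1,2-diketone F7. Condensation with p-toluenesulfonyl hydrazide (MeOH/THF, cat. AcOH) is expected at the less hindered carbonyl, the one next to ring B, giving the mono-tosylhydrazone F8. Bamford–Stevens elimination of sulfinate with DBU in CH2Cl2 at room temperature comes back to the route at 13.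

**Step 3.** Metalation may occur at the wrong site, next to the methyl ether or at the benzylic–allylic CH2 (which both oxygens flank), so that bromine enters the wrong position or the side chain is scrambled. The fallback places bromine first and the side chain last. Setting out from 1, amine-mediated ortho-bromination (NBS, i-Pr2NH cat., CH2Cl2, −78 → 0 °C) gives 2-bromo-5-methoxyphenol F9, which is also an article of commerce. Protection with MOMCl and i-Pr2NEt gives 1-bromo-4-methoxy-2-(methoxymethoxy)benzene F10. Deprotonation between the two oxygens with lithium 2,2,6,6-tetramethylpiperidide in THF at −78 °C, which does not exchange the bromine, gives the aryllithium F11. CuI-catalysed allylation of F11 with 3 comes back to the route at 7.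

**Step 4.** The liberated phenol may add under acid to the neighbouring alkene (chroman formation), and methanol or HCl may add to the alkenes if the acetal cleavage is slow. The fallback changes the directing group to one that leaves under much weaker acid:
- Setting out from 1, 3,4-dihydro-2H-pyran and pyridinium p-toluenesulfonate in CH2Cl2 give the tetrahydropyranyl ether F12.
- Lithiation as in step 2 gives the aryllithium F13, and allylation with 3 gives the geranyl tetrahydropyranyl ether F14.
- Lithiation as in step 3 gives the aryllithium F15, and bromination gives the bromo tetrahydropyranyl ether F16.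
- Pyridinium p-toluenesulfonate in MeOH at room temperature then frees the phenol under conditions too mild to protonate the alkene and comes back to the route at 8.

## Further compounds

F1 | step 9 | racemic 5,7-bis(tert-butyldimethylsilyloxy)-3-[2-(tert-butyldimethylsilyloxy)-3-geranyl-4-methoxyphenyl]chroman-4-one | COc1ccc(C2COc3cc(O[Si](C)(C)C(C)(C)C)cc(O[Si](C)(C)C(C)(C)C)c3C2=O)c(O[Si](C)(C)C(C)(C)C)c1C/C=C(\C)CCC=C(C)C
F2 | step 9 | (3S,4S)-5,7-bis(tert-butyldimethylsilyloxy)-3-[2-(tert-butyldimethylsilyloxy)-3-geranyl-4-methoxyphenyl]chroman-4-ol (cis) | COc1ccc([C@H]2COc3cc(O[Si](C)(C)C(C)(C)C)cc(O[Si](C)(C)C(C)(C)C)c3[C@H]2O)c(O[Si](C)(C)C(C)(C)C)c1C/C=C(\C)CCC=C(C)C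
F3 | step 7 | lithium enolate of 2',4'-bis(tert-butyldimethylsilyloxy)-6'-methoxyacetophenone | COc1cc(O[Si](C)(C)C(C)(C)C)cc(O[Si](C)(C)C(C)(C)C)c1C(=C)O[Li]
F4 | step 7 | 4,4,4-trifluoro-1-[2-methoxy-4,6-bis(tert-butyldimethylsilyloxy)phenyl]butane-1,3-dione | COc1cc(O[Si](C)(C)C(C)(C)C)cc(O[Si](C)(C)C(C)(C)C)c1C(=O)CC(=O)C(F)(F)F
F5 | step 7 | 2-diazo-1-[2-methoxy-4,6-bis(tert-butyldimethylsilyloxy)phenyl]ethanone | COc1cc(O[Si](C)(C)C(C)(C)C)cc(O[Si](C)(C)C(C)(C)C)c1C(=O)C=[N+]=[N-]
F6 | step 7 | tert-butyl(2-geranyl-6-iodo-3-methoxyphenoxy)dimethylsilane | COc1ccc(I)c(O[Si](C)(C)C(C)(C)C)c1C/C=C(\C)CCC=C(C)C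
F7 | step 8 | 1-[2-methoxy-4,6-bis(tert-butyldimethylsilyloxy)phenyl]-2-[2-(tert-butyldimethylsilyloxy)-3-geranyl-4-methoxyphenyl]ethane-1,2-dione | COc1cc(O[Si](C)(C)C(C)(C)C)cc(O[Si](C)(C)C(C)(C)C)c1C(=O)C(=O)c1ccc(OC)c(C/C=C(\C)CCC=C(C)C)c1O[Si](C)(C)C(C)(C)C
F8 | step 8 | 2-(p-toluenesulfonylhydrazono) derivative of F7 at the carbonyl next to ring B | COc1cc(O[Si](C)(C)C(C)(C)C)cc(O[Si](C)(C)C(C)(C)C)c1C(=O)C(=NNS(=O)(=O)c1ccc(C)cc1)c1ccc(OC)c(C/C=C(\C)CCC=C(C)C)c1O[Si](C)(C)C(C)(C)C
F9 | step 3 | 2-bromo-5-methoxyphenol | COc1ccc(Br)c(O)c1
F10 | step 3 | 1-bromo-4-methoxy-2-(methoxymethoxy)benzene | COCOc1cc(OC)ccc1Br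
F11 | step 3 | [3-bromo-6-methoxy-2-(methoxymethoxy)phenyl]lithium | COCOc1c(Br)ccc(OC)c1[Li]
F12 | step 4 | 2-(3-methoxyphenoxy)tetrahydro-2H-pyran | COc1cccc(OC2CCCCO2)c1
F13 | step 4 | [2-methoxy-6-(tetrahydro-2H-pyran-2-yloxy)phenyl]lithium | COc1cccc(OC2CCCCO2)c1[Li]
F14 | step 4 | 2-(2-geranyl-3-methoxyphenoxy)tetrahydro-2H-pyran | COc1cccc(OC2CCCCO2)c1C/C=C(\C)CCC=C(C)C
F15 | step 4 | [3-geranyl-4-methoxy-2-(tetrahydro-2H-pyran-2-yloxy)phenyl]lithium | COc1ccc([Li])c(OC2CCCCO2)c1C/C=C(\C)CCC=C(C)C
F16 | step 4 | 2-(6-bromo-2-geranyl-3-methoxyphenoxy)tetrahydro-2H-pyran | COc1ccc(Br)c(OC2CCCCO2)c1C/C=C(\C)CCC=C(C)C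
A1 | alternative 1 | (E)-1-diazo-4-[5,7-bis(methoxymethoxy)-4-oxo-4H-chromen-3-yl]but-3-en-2-one | [N-]=[N+]=CC(=O)/C=C/c1coc2cc(OCOC)cc(OCOC)c2c1=O
A2 | alternative 1 | (E)-4-[5,7-bis(methoxymethoxy)-4-oxo-4H-chromen-3-yl]buta-1,3-dien-1-one (vinylketene) | O=C=C/C=C/c1coc2cc(OCOC)cc(OCOC)c2c1=O
A3 | alternative 1 | (E)-1-methoxy-5,9-dimethyldeca-4,8-dien-1-yne | COC#CC/C=C(\C)CCC=C(C)C
A4 | alternative 1 | 3'-geranyl-2'-hydroxy-4'-methoxy-5,7-bis(methoxymethoxy)isoflavone | COCOc1cc(OCOC)c2c(c1)occ(-c1ccc(OC)c(C/C=C(\C)CCC=C(C)C)c1O)c2=O
A5 | alternative 2 | 5,7-bis(tert-butyldimethylsilyloxy)-2,2-dimethyl-4H-1,3-benzodioxin-4-one | CC1(C)OC(=O)c2c(O[Si](C)(C)C(C)(C)C)cc(O[Si](C)(C)C(C)(C)C)cc2O1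
A6 | alternative 2 | 3,5-bis(tert-butyldimethylsilyloxy)-6-(oxomethylidene)cyclohexa-2,4-dien-1-one (quinoketene) | O=C=C1C(=O)C=C(O[Si](C)(C)C(C)(C)C)C=C1O[Si](C)(C)C(C)(C)C
A7 | alternative 2 | tert-butyl{2-geranyl-3-methoxy-6-[(E)-2-methoxyethenyl]phenoxy}dimethylsilane | CO/C=C/c1ccc(OC)c(C/C=C(\C)CCC=C(C)C)c1O[Si](C)(C)C(C)(C)C
A8 | alternative 2 | 2-methoxy-5,7-bis(tert-butyldimethylsilyloxy)-3-[2-(tert-butyldimethylsilyloxy)-3-geranyl-4-methoxyphenyl]chroman-4-one, C2 and C3 not controlled | COC1Oc2cc(O[Si](C)(C)C(C)(C)C)cc(O[Si](C)(C)C(C)(C)C)c2C(=O)C1c1ccc(OC)c(C/C=C(\C)CCC=C(C)C)c1O[Si](C)(C)C(C)(C)C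
A9 | alternative 3 | (2S,3R)-3-[2-bromo-4,6-bis(methoxymethoxy)phenyl]-3-(tert-butyldimethylsilyloxy)-2-[3-geranyl-4-methoxy-2-(methoxymethoxy)phenyl]propan-1-ol | COc1ccc([C@@H](CO)[C@@H](O[Si](C)(C)C(C)(C)C)c2c(Br)cc(OCOC)cc2OCOC)c(OCOC)c1C/C=C(\C)CCC=C(C)C
A10 | alternative 3 | trans-(3S,4R)-4-(tert-butyldimethylsilyloxy)-3-[3-geranyl-4-methoxy-2-(methoxymethoxy)phenyl]-5,7-bis(methoxymethoxy)chroman | COc1ccc([C@H]2COc3cc(OCOC)cc(OCOC)c3[C@@H]2O[Si](C)(C)C(C)(C)C)c(OCOC)c1C/C=C(\C)CCC=C(C)C
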